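## Retrosynthetic overview

1. The target comes from a protected tetralone by one-pot O-debenzylation and O-desilylation.
2. The phenol ring B is closed by a catalyst-controlled vinylogous aldol condensation/aromatisation onto one of the two enantiotopic ring carbonyls of a Cs-symmetric 2-acyl-5-silyloxycyclohexane-1,3-dione; this sets C3.
3. The triketone comes from C-acylation of prochiral 5-silyloxycyclohexane-1,3-dione (made by dearomatising reduction of phloroglucinol) with a 4-pyronyl-3-phenylbut-2-enoic acid.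
4. The acid comes from Michael addition of lithiated O-benzyl triacetic acid lactone to tert-butyl phenylpropiolate.
5. Ring order: ring A (from phloroglucinol) and the pyrone (from triacetic acid lactone) arrive preformed; benzene ring B is formed last, in the key step.

Assumption: tert-butyl 3-phenylpropiolate and TRIP are purchasable; whichever TRIP enantiomer gives the 3S series is used.

## Route

Step 1
Reactants: 1 phloroglucinol (benzene-1,3,5-triol)
Product: 2 5-hydroxycyclohexane-1,3-dione (dihydrophloroglucinol; achiral)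
Conditions: NaBH4, H2O, 0 °C→rt; then 2 M HCl to pH 3, 0 °C
Reagents that add atoms: none
Why: Phloroglucinol reacts through its triketo tautomer, so hydride adds to one C=O (dearomatising borohydride reduction) and the resulting vinylogous-acid enolate resists further reduction; the product is achiral.

Step 2
Reactants: 2 5-hydroxycyclohexane-1,3-dione
Product: 4 5-(tert-butyldimethylsilyloxy)cyclohexane-1,3-dione (achiral; prochiral at C5), via bis-silyl enone 3 (not isolated)
Conditions: TBSCl (2.5 equiv), imidazole, DMF, 0 °C→rt; then 1 M aq. citric acid/THF, rt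
Reagents that add atoms: tert-butyldimethylsilyl chloride, CC(C)(C)[Si](C)(C)Cl
Why: Exhaustive silylation followed by selective hydrolysis of the labile vinylogous silyl ester leaves only the secondary TBS ether (silyl ether protection), which blocks O-acylation and dehydration to a resorcinol later.

Step 3
Reactants: 5 triacetic acid lactone (4-hydroxy-6-methyl-2H-pyran-2-one)
Product: 6 4-(benzyloxy)-6-methyl-2H-pyran-2-one
Conditions: BnBr, K2CO3, DMF, rt
Reagents that add atoms: benzyl bromide, BrCc1ccccc1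
Why: Williamson O-alkylation of the acidic 4-OH gives the benzyl vinylogous ester, which is stable to LDA and TFA and removable by hydrogenolysis.

Step 4
Reactants: 6 4-(benzyloxy)-6-methyl-2H-pyran-2-one; 7 tert-butyl 3-phenylprop-2-ynoate
Product: 9 tert-butyl (2E)-4-[4-(benzyloxy)-2-oxo-2H-pyran-6-yl]-3-phenylbut-2-enoate, via lithiated pyrone 8 (not isolated)
Conditions: LDA (1.05 equiv), THF, −78 °C; then 7, −78→−40 °C; AcOH quench
Reagents that add atoms: none
Why: Vinylogous deprotonation of the 6-methyl group gives an extended dienolate that undergoes Michael addition to the ynoate β-carbon (the tert-butyl ester suppresses 1,2-addition), and proton transfer gives the more stable E-enoate with the ester trans to phenyl.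

Step 5
Reactants: 9 tert-butyl (2E)-4-[4-(benzyloxy)-2-oxo-2H-pyran-6-yl]-3-phenylbut-2-enoate
Product: 10 (2E)-4-[4-(benzyloxy)-2-oxo-2H-pyran-6-yl]-3-phenylbut-2-enoic acid
Conditions: TFA/CH2Cl2 (1:3), rt
Reagents that add atoms: none
Why: Acidolysis of the tert-butyl ester (E1 loss of isobutene) frees the acid while the benzyl vinylogous ester and the pyrone are stable to TFA.

Step 6
Reactants: 10 (2E)-4-[4-(benzyloxy)-2-oxo-2H-pyran-6-yl]-3-phenylbut-2-enoic acid; 4 5-(tert-butyldimethylsilyloxy)cyclohexane-1,3-dione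
Product: 12 2-{(2E)-4-[4-(benzyloxy)-2-oxo-2H-pyran-6-yl]-3-phenylbut-2-enoyl}-5-(tert-butyldimethylsilyloxy)cyclohexane-1,3-dione (chelated enol; achiral), via enol ester 11 (not isolated)
Conditions: DCC (1.1 equiv), DMAP (1.2 equiv), CH2Cl2, 0 °C→rt
Reagents that add atoms: none
Why: Steglich O-acylation of the dione enol is followed by a DMAP-mediated 1,3-O→C acyl shift (Fries-type) to the thermodynamically favoured, hydrogen-bond-chelated 2-acyl-1,3-dione.

Step 7
Reactants: 12 2-{(2E)-4-[4-(benzyloxy)-2-oxo-2H-pyran-6-yl]-3-phenylbut-2-enoyl}-5-(tert-butyldimethylsilyloxy)cyclohexane-1,3-dione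
Product: 14 (3S)-5-[4-(benzyloxy)-2-oxo-2H-pyran-6-yl]-3-(tert-butyldimethylsilyloxy)-8-hydroxy-6-phenyl-3,4-dihydronaphthalen-1(2H)-one, via aldol adduct 13 (not isolated)
Conditions: the appropriate enantiomer of TRIP (10 mol %), 4 Å MS, toluene, 50 °C
Reagents that add atoms: none
Why: Proposed new method: the chiral phosphoric acid promotes γ-enolisation of the enoyl chain to a dienol and hydrogen-bonds one ring carbonyl, so the γ-carbon (bearing the pyrone) attacks that carbonyl anti to the OTBS group in a six-membered vinylogous aldol transition state; because anti attack on the two enantiotopic carbonyls needs opposite carbonyl faces, the catalyst's face preference becomes a choice between the two carbonyls and C5 of the dione becomes the (S)-stereocentre C3, after which dehydration and enolisation give the phenol irreversibly; the closest known reaction type is the chiral-phosphoric-acid-catalysed desymmetrising intramolecular aldol condensation of prochiral 1,3-diones (Robinson/Hajos–Parrish type).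

Step 8
Reactants: 14 (3S)-5-[4-(benzyloxy)-2-oxo-2H-pyran-6-yl]-3-(tert-butyldimethylsilyloxy)-8-hydroxy-6-phenyl-3,4-dihydronaphthalen-1(2H)-one
Product: 16 wailupemycin F [(3S)-3,8-dihydroxy-5-(4-hydroxy-2-oxo-2H-pyran-6-yl)-6-phenyl-3,4-dihydronaphthalen-1(2H)-one], via debenzylated silyl ether 15 (not isolated)
Conditions: H2 (1 atm), 10% Pd/C, THF, rt; filter; then HF·pyridine, THF, 0 °C→rt
Reagents that add atoms: none
Why: Neutral hydrogenolysis cleaves the benzyl vinylogous ester faster than it touches the chelated aryl ketone or the pyrone, and buffered fluoride desilylation frees the carbinol without the E1cB elimination that base would cause, so C3 is untouched.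

## Compound list

1 | phloroglucinol | Oc1cc(O)cc(O)c1 | starting material
2 | 5-hydroxycyclohexane-1,3-dione | O=C1CC(O)CC(=O)C1 | intermediate
3 | rac-3,5-bis(tert-butyldimethylsilyloxy)cyclohex-2-en-1-one | O=C1C=C(O[Si](C)(C)C(C)(C)C)CC(O[Si](C)(C)C(C)(C)C)C1 | intermediate
4 | 5-(tert-butyldimethylsilyloxy)cyclohexane-1,3-dione | O=C1CC(O[Si](C)(C)C(C)(C)C)CC(=O)C1 | intermediate
5 | triacetic acid lactone (4-hydroxy-6-methyl-2H-pyran-2-one) | Cc1cc(O)cc(=O)o1 | starting material
6 | 4-(benzyloxy)-6-methyl-2H-pyran-2-one | Cc1cc(OCc2ccccc2)cc(=O)o1 | intermediate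
7 | tert-butyl 3-phenylprop-2-ynoate | CC(C)(C)OC(=O)C#Cc1ccccc1 | starting material
8 | 4-(benzyloxy)-6-(lithiomethyl)-2H-pyran-2-one | [Li]Cc1cc(OCc2ccccc2)cc(=O)o1 | intermediate
9 | tert-butyl (2E)-4-[4-(benzyloxy)-2-oxo-2H-pyran-6-yl]-3-phenylbut-2-enoate | CC(C)(C)OC(=O)/C=C(\Cc1cc(OCc2ccccc2)cc(=O)o1)c1ccccc1 | intermediate
10 | (2E)-4-[4-(benzyloxy)-2-oxo-2H-pyran-6-yl]-3-phenylbut-2-enoic acid | OC(=O)/C=C(\Cc1cc(OCc2ccccc2)cc(=O)o1)c1ccccc1 | intermediate
11 | rac-5-(tert-butyldimethylsilyloxy)-3-oxocyclohex-1-en-1-yl (2E)-4-[4-(benzyloxy)-2-oxo-2H-pyran-6-yl]-3-phenylbut-2-enoate | O=C1C=C(OC(=O)/C=C(\Cc2cc(OCc3ccccc3)cc(=O)o2)c2ccccc2)CC(O[Si](C)(C)C(C)(C)C)C1 | intermediate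
12 | 2-{(2E)-4-[4-(benzyloxy)-2-oxo-2H-pyran-6-yl]-3-phenylbut-2-enoyl}-5-(tert-butyldimethylsilyloxy)cyclohexane-1,3-dione (drawn as the triketo tautomer; achiral) | O=C1CC(O[Si](C)(C)C(C)(C)C)CC(=O)C1C(=O)/C=C(\Cc1cc(OCc2ccccc2)cc(=O)o1)c1ccccc1 | intermediate
13 | (3S)-5-[4-(benzyloxy)-2-oxo-2H-pyran-6-yl]-3-(tert-butyldimethylsilyloxy)-4a,8-dihydroxy-6-phenyl-3,4,4a,5-tetrahydronaphthalen-1(2H)-one (C4a and C5 not controlled; both are lost on dehydration) | O=C1C[C@@H](O[Si](C)(C)C(C)(C)C)CC2(O)C(c3cc(OCc4ccccc4)cc(=O)o3)C(c3ccccc3)=CC(O)=C12 | intermediate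
14 | (3S)-5-[4-(benzyloxy)-2-oxo-2H-pyran-6-yl]-3-(tert-butyldimethylsilyloxy)-8-hydroxy-6-phenyl-3,4-dihydronaphthalen-1(2H)-one | O=C1C[C@@H](O[Si](C)(C)C(C)(C)C)Cc2c1c(O)cc(-c1ccccc1)c2-c1cc(OCc2ccccc2)cc(=O)o1 | intermediate
15 | (3S)-3-(tert-butyldimethylsilyloxy)-8-hydroxy-5-(4-hydroxy-2-oxo-2H-pyran-6-yl)-6-phenyl-3,4-dihydronaphthalen-1(2H)-one | O=C1C[C@@H](O[Si](C)(C)C(C)(C)C)Cc2c1c(O)cc(-c1ccccc1)c2-c1cc(O)cc(=O)o1 | intermediate
16 | wailupemycin F, (3S)-3,8-dihydroxy-5-(4-hydroxy-2-oxo-2H-pyran-6-yl)-6-phenyl-3,4-dihydronaphthalen-1(2H)-one | O=C1C[C@@H](O)Cc2c1c(O)cc(-c1ccccc1)c2-c1cc(O)cc(=O)o1 | target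

## Step count and risks

Total steps: 8. Longest linear sequence: 6 steps (5 → 6 → 9 → 10 → 12 → 14 → 16; steps 3–8).

**Step 7 (most likely to fail).** The enantiotopic-carbonyl selection is unprecedented for an enolised 2-acyl-1,3-dione, the acidic triketone may catalyse a racemic background reaction, and the sense of induction is not predictable. Fallback: starting from 12, the ring closure is run without stereocontrol (diphenyl phosphate 10 mol %, toluene, 60 °C) to give the racemic silyl ether F1. HF·pyridine removes the silyl group to give the racemic hydroxy tetralone F2. Dess–Martin periodinane oxidises the carbinol, and the resulting β-diketone tautomerises to the achiral naphthalenetriol F3. The stereocentre is then set by a dearomatising Noyori transfer hydrogenation of F3 through its 1,3-diketo tautomer (RuCl(p-cymene)(TsDPEN), HCO2H/Et3N, catalyst enantiomer chosen for S); this reduces the non-conjugated C3 carbonyl, leaves the chelated aryl ketone, and gives the (S)-hydroxy tetralone F4. Hydrogenolysis of the benzyl group (H2, Pd/C) comes back to the route at 16.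

**Step 4.** The dienolate may add 1,2 to the ester, or the more acidic product may add to a second ynoate. Fallback: starting from 6, the lithiated pyrone 8 (made with 2 equiv LDA) is C-acylated with N-methoxy-N-methylbenzamide to give the phenacyl pyrone F5. The cerium enolate of tert-butyl acetate (LDA, CeCl3, THF, −78 °C) adds to this enolisable ketone to give the racemic β-hydroxy ester F6. TFA then dehydrates the tertiary benzylic alcohol and cleaves the tert-butyl ester in one operation, coming back to the route at 10.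

**Step 6.** The β,β-disubstituted, γ-acidic enoic acid may form a vinylketene or undergo the O→C acyl shift sluggishly. Fallback: starting from 4, DCC/DMAP coupling with commercial 3-phenylpropiolic acid gives the alkynoate enol ester F7. Its DMAP-mediated acyl shift gives the alkynoyl triketone F8, which closes spontaneously (6-endo-dig oxa-Michael) to the γ-pyrone F9. The lithiated pyrone 8 then adds to C2 of F9 and the ring opens by expulsion of the dione enolate (addition–elimination at a 4-pyranone), which after acidic work-up comes back to the route at 12.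

## Further compounds

F1 | step 7 | rac-5-[4-(benzyloxy)-2-oxo-2H-pyran-6-yl]-3-(tert-butyldimethylsilyloxy)-8-hydroxy-6-phenyl-3,4-dihydronaphthalen-1(2H)-one | O=C1CC(O[Si](C)(C)C(C)(C)C)Cc2c1c(O)cc(-c1ccccc1)c2-c1cc(OCc2ccccc2)cc(=O)o1
F2 | step 7 | rac-5-[4-(benzyloxy)-2-oxo-2H-pyran-6-yl]-3,8-dihydroxy-6-phenyl-3,4-dihydronaphthalen-1(2H)-one | O=C1CC(O)Cc2c1c(O)cc(-c1ccccc1)c2-c1cc(OCc2ccccc2)cc(=O)o1
F3 | step 7 | 4-(benzyloxy)-6-(4,5,7-trihydroxy-2-phenylnaphthalen-1-yl)-2H-pyran-2-one | Oc1cc(O)cc2c(-c3cc(OCc4ccccc4)cc(=O)o3)c(-c3ccccc3)cc(O)c12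
F4 | step 7 | (3S)-5-[4-(benzyloxy)-2-oxo-2H-pyran-6-yl]-3,8-dihydroxy-6-phenyl-3,4-dihydronaphthalen-1(2H)-one | O=C1C[C@@H](O)Cc2c1c(O)cc(-c1ccccc1)c2-c1cc(OCc2ccccc2)cc(=O)o1
F5 | step 4 | 4-(benzyloxy)-6-(2-oxo-2-phenylethyl)-2H-pyran-2-one | O=C(Cc1cc(OCc2ccccc2)cc(=O)o1)c1ccccc1
F6 | step 4 | rac-tert-butyl 4-[4-(benzyloxy)-2-oxo-2H-pyran-6-yl]-3-hydroxy-3-phenylbutanoate | CC(C)(C)OC(=O)CC(O)(Cc1cc(OCc2ccccc2)cc(=O)o1)c1ccccc1
F7 | step 6 | rac-5-(tert-butyldimethylsilyloxy)-3-oxocyclohex-1-en-1-yl 3-phenylprop-2-ynoate | O=C1C=C(OC(=O)C#Cc2ccccc2)CC(O[Si](C)(C)C(C)(C)C)C1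
F8 | step 6 | 5-(tert-butyldimethylsilyloxy)-2-(3-phenylprop-2-ynoyl)cyclohexane-1,3-dione | O=C1CC(O[Si](C)(C)C(C)(C)C)CC(=O)C1C(=O)C#Cc1ccccc1
F9 | step 6 | rac-7-(tert-butyldimethylsilyloxy)-2-phenyl-7,8-dihydro-4H-chromene-4,5(6H)-dione | O=C1CC(O[Si](C)(C)C(C)(C)C)Cc2oc(-c3ccccc3)cc(=O)c12
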